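Both end rings are the same (2R,3R)-2,3-dihydroxy-β ring, so one C15 phosphonium salt is used twice around the C10 dialdehyde, and the sulfate is put on at the C25 aldehyde stage. The ring rests on a Diels–Alder reaction that makes the C4–C5 bond (ring CH2 to the methyl-bearing alkene carbon) and the C1–C6 bond (gem-dimethyl carbon to the chain-bearing alkene carbon) at once: the silyl dienol ether of mesityl oxide adds to ethyl but-2-ynoate. The tetrasubstituted C5=C6 alkene next to quaternary C1 is thus read as an alkyne, and the C2=C3 silyl enol ether of the adduct delivers the trans-diol by one asymmetric hydroboration.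

Key step: step 2

Remark on numbering: carotenoid numbering is used for the ring (C1 = CMe2, C2 and C3 = carbinol carbons, C4 = CH2, C5 = methyl-bearing alkene carbon, C6 = alkene carbon carrying the polyene).
Remark on the protonation state: the target is drawn as the free hydrogen sulfate, so the route reaches its sodium salt first and protonates it in the last operation; the salt is the form to store.
Remark on alkene geometry: each Wittig step is expected to give E/Z mixtures at the new double bond, which are equilibrated to the all-E polyene with catalytic iodine.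

Step 1
Reactants: 1 mesityl oxide (4-methylpent-3-en-2-one)
Product: 3 triethyl[(4-methylpenta-1,3-dien-2-yl)oxy]silane, via lithium 4-methylpenta-1,3-dien-2-olate 2 (not isolated)
Conditions: LiN(i-Pr)2 (1.1 equiv), THF, −78 °C; Et3SiCl, −78 °C → rt
Reagents that add atoms: chlorotriethylsilane, CC[Si](Cl)(CC)CC
Why: Kinetic deprotonation of the enone at its acetyl methyl group gives the cross-conjugated lithium dienolate, which is trapped on oxygen (silyl enol ether formation) to give the 2-silyloxydiene.

Step 2
Reactants: 3 triethyl[(4-methylpenta-1,3-dien-2-yl)oxy]silane; 4 ethyl but-2-ynoate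
Product: 5 ethyl 2,6,6-trimethyl-4-(triethylsilyloxy)cyclohexa-1,4-diene-1-carboxylate
Conditions: neat, equimolar amounts, BHT (1 mol %), base-washed sealed tube, 140 °C, 48 h
Reagents that add atoms: none
Why: A thermal, concerted but asynchronous normal-electron-demand Diels–Alder [4+2] cycloaddition joins the two diene termini of 3 to the two alkyne carbons of 4, so the CH2–C(Me) bond (C4–C5) and the CMe2–C(CO2Et) bond (C1–C6) form in one operation and leave the C5=C6 and C2=C3 double bonds of a cyclohexa-1,4-diene. The closest known reaction type is the cycloaddition of 2-silyloxybuta-1,3-dienes, including 4,4-dialkyl ones, to acetylenic esters. The six-membered ring is closed by intermolecular suprafacial [4π+2π] cycloaddition; no stereocentre is created, and the quaternary C1 blocks aromatisation of the adduct. The step needs regioselectivity: the CH2 terminus, β to the silyloxy group and remote from the two methyl donors, carries the largest HOMO coefficient and bonds to the β-carbon of the ynoate, so the silyloxy group ends 1,4 and the gem-dimethyl carbon 1,2 to the ester-bearing carbon, the two directing effects reinforcing each other. It also needs the silyl enol ether to survive, which the triethylsilyl group and acid-free glassware should secure. The Z-methyl group of the diene disfavours the s-cis conformer and slows the reaction, hence the absence of solvent and the temperature.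

Step 3
Reactants: 5 ethyl 2,6,6-trimethyl-4-(triethylsilyloxy)cyclohexa-1,4-diene-1-carboxylate
Product: 7 ethyl (4R,5R)-5-hydroxy-2,6,6-trimethyl-4-(triethylsilyloxy)cyclohex-1-ene-1-carboxylate, via isopinocampheyl(alkyl)borane 6 (not isolated)
Conditions: IpcBH2 (from (−)-α-pinene, 1.2 equiv), Et2O, −25 → 0 °C; then 3 M NaOH, 30% H2O2, 0 °C
Reagents that add atoms: hydrogen peroxide, OO
Why: Asymmetric hydroboration–oxidation of the trisubstituted silyl enol ether with monoisopinocampheylborane puts boron on C2 (β to oxygen) and hydrogen on C3 from the same face, so oxidation with retention fixes the trans 2-OH/3-OSiEt3 relationship, while the isopinocampheyl group selects the face (the (−)-α-pinene series is predicted for (2R,3R) by analogy with 1-substituted cycloalkenes and is to be confirmed, the antipode being equally available); the conjugated tetrasubstituted alkene and the ester should not react.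

Step 4
Reactants: 7 ethyl (4R,5R)-5-hydroxy-2,6,6-trimethyl-4-(triethylsilyloxy)cyclohex-1-ene-1-carboxylate
Product: 8 [(4R,5R)-5-hydroxy-2,6,6-trimethyl-4-(triethylsilyloxy)cyclohex-1-en-1-yl]methanol
Conditions: i-Bu2AlH (3.5 equiv), CH2Cl2, −78 → 0 °C; aqueous work-up
Reagents that add atoms: none
Why: Hydride reduction of the conjugated ester to the allylic primary alcohol, with one equivalent of hydride spent on the free hydroxyl and the silyl ether and both stereocentres untouched.

Step 5
Reactants: 8 [(4R,5R)-5-hydroxy-2,6,6-trimethyl-4-(triethylsilyloxy)cyclohex-1-en-1-yl]methanol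
Product: 9 (4R,5R)-5-hydroxy-2,6,6-trimethyl-4-(triethylsilyloxy)cyclohex-1-ene-1-carbaldehyde
Conditions: MnO2 (activated, 15 equiv), CH2Cl2, rt
Reagents that add atoms: none
Why: Allylic oxidation with MnO2 is selective for the allylic primary alcohol over the neopentylic secondary hydroxyl, and a lactol cannot form because it would need a bridgehead double bond.

Step 6
Reactants: 9 (4R,5R)-5-hydroxy-2,6,6-trimethyl-4-(triethylsilyloxy)cyclohex-1-ene-1-carbaldehyde; 10 diethyl (2-oxopropyl)phosphonate
Product: 11 (3E)-4-[(4R,5R)-5-hydroxy-2,6,6-trimethyl-4-(triethylsilyloxy)cyclohex-1-en-1-yl]but-3-en-2-one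
Conditions: Ba(OH)2 (activated, 0.8 equiv), THF/H2O 40:1, rt → 40 °C
Reagents that add atoms: none
Why: Horner–Wadsworth–Emmons olefination under mild Ba(OH)2 conditions, in which the small β-ketophosphonate anion should add even to the hindered cyclocitral-type aldehyde and give the E enone.

Step 7
Reactants: 11 (3E)-4-[(4R,5R)-5-hydroxy-2,6,6-trimethyl-4-(triethylsilyloxy)cyclohex-1-en-1-yl]but-3-en-2-one; 12 vinylmagnesium bromide
Product: 13 (1E)-1-[(4R,5R)-5-hydroxy-2,6,6-trimethyl-4-(triethylsilyloxy)cyclohex-1-en-1-yl]-3-methylpenta-1,4-dien-3-ol (both epimers at the new carbinol carbon)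
Conditions: CH2=CHMgBr (3 equiv), THF, −40 → 0 °C; then H2O
Reagents that add atoms: none
Why: 1,2-Addition of the vinyl Grignard reagent to the dienone, as in the conversion of ionones into vinyl carbinols; the new carbinol centre is formed as both epimers, which is immaterial because it is planarised in step 8.

Step 8
Reactants: 13 (1E)-1-[(4R,5R)-5-hydroxy-2,6,6-trimethyl-4-(triethylsilyloxy)cyclohex-1-en-1-yl]-3-methylpenta-1,4-dien-3-ol; 14 triphenylphosphine hydrobromide
Product: 15 [(2E,4E)-5-[(4R,5R)-4,5-dihydroxy-2,6,6-trimethylcyclohex-1-en-1-yl]-3-methylpenta-2,4-dien-1-yl]triphenylphosphonium bromide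
Conditions: PPh3·HBr (1.3 equiv), MeOH, 0 °C → rt, 16 h
Reagents that add atoms: none
Why: Acid ionisation of the bis-allylic tertiary alcohol gives a delocalised pentadienyl cation that PPh3 captures at the unhindered terminus (allylic transposition), giving the conjugated (2E,4E) salt, while the acidic methanol cleaves the triethylsilyl ether, so any silyl group that has migrated or been lost earlier converges on the same diol salt.

Step 9
Reactants: 15 [(2E,4E)-5-[(4R,5R)-4,5-dihydroxy-2,6,6-trimethylcyclohex-1-en-1-yl]-3-methylpenta-2,4-dien-1-yl]triphenylphosphonium bromide; 16 (2E,4E,6E)-2,7-dimethylocta-2,4,6-trienedial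
Product: 17 (2E,4E,6E,8E,10E,12E)-13-[(4R,5R)-4,5-dihydroxy-2,6,6-trimethylcyclohex-1-en-1-yl]-2,7,11-trimethyltrideca-2,4,6,8,10,12-hexaenal
Conditions: dialdehyde in threefold excess, NaOMe (1.1 equiv, slow addition), CH2Cl2/MeOH, −10 °C → rt; then I2 (cat.), CH2Cl2, rt, daylight
Reagents that add atoms: none
Why: Wittig olefination of one aldehyde group of the symmetrical dialdehyde, kept in excess to suppress double condensation, builds the C11=C12 bond, and iodine-catalysed equilibration should give the all-E polyene.

Step 10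
Reactants: 17 (2E,4E,6E,8E,10E,12E)-13-[(4R,5R)-4,5-dihydroxy-2,6,6-trimethylcyclohex-1-en-1-yl]-2,7,11-trimethyltrideca-2,4,6,8,10,12-hexaenal
Product: 18 sodium (2R,3R)-2-hydroxy-12'-oxo-12'-apo-β-caroten-3-yl sulfate (the 3-O-sulfate of 17 as its sodium salt)
Conditions: SO3·pyridine (1.1 equiv), pyridine/DMF, −10 → 0 °C; then aq NaHCO3
Reagents that add atoms: sulfur trioxide–pyridine complex, O=S(=O)=O.c1ccncc1; sodium hydrogencarbonate, [Na+].OC(=O)[O-]
Why: O-Sulfation with SO3·pyridine should go to the C3 hydroxyl, flanked by a CH2 group, in preference to the C2 hydroxyl, which is neopentylic and gauche to both methyl groups on C1, and the negative charge of the monosulfate disfavours a second sulfation; the stereocentres are not touched.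

Step 11
Reactants: 18 sodium (2R,3R)-2-hydroxy-12'-oxo-12'-apo-β-caroten-3-yl sulfate; 15 [(2E,4E)-5-[(4R,5R)-4,5-dihydroxy-2,6,6-trimethylcyclohex-1-en-1-yl]-3-methylpenta-2,4-dien-1-yl]triphenylphosphonium bromide
Product: 20 (2R,3R,2'R,3'R)-2,2',3'-trihydroxy-β,β-caroten-3-yl hydrogen sulfate (nostoxanthin 3-sulfate), via sodium nostoxanthin 3-sulfate 19 (not isolated)
Conditions: phosphonium salt (1.3 equiv), NaOMe (1.4 equiv), MeOH/CH2Cl2, 0 °C → rt; I2 (cat.), rt, daylight; then cold 0.05 M HCl, extraction into n-BuOH/EtOAc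
Reagents that add atoms: none
Why: A second Wittig olefination with the same ylide closes the C40 chain at the last chain double bond (a sulfate monoester anion is inert to ylide and methoxide), iodine equilibration should give the all-E isomer, and brief cold acidification protonates the sulfate.

Compound list
1 | mesityl oxide (4-methylpent-3-en-2-one) | CC(=O)C=C(C)C | starting material
2 | lithium 4-methylpenta-1,3-dien-2-olate | [Li+].[O-]C(=C)C=C(C)C | intermediate (not isolated)
3 | triethyl[(4-methylpenta-1,3-dien-2-yl)oxy]silane | C=C(O[Si](CC)(CC)CC)C=C(C)C | intermediate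
4 | ethyl but-2-ynoate | CC#CC(=O)OCC | starting material
5 | ethyl 2,6,6-trimethyl-4-(triethylsilyloxy)cyclohexa-1,4-diene-1-carboxylate | CCOC(=O)C1=C(C)CC(O[Si](CC)(CC)CC)=CC1(C)C | intermediate
6 | ethyl (4R,5R)-5-[hydrido(isopinocampheyl)boranyl]-2,6,6-trimethyl-4-(triethylsilyloxy)cyclohex-1-ene-1-carboxylate (isopinocampheyl from (−)-α-pinene) | C[C@@H]1[C@@H](B[C@H]3[C@H](O[Si](CC)(CC)CC)CC(C)=C(C(=O)OCC)C3(C)C)C[C@H]2C[C@@H]1C2(C)C | intermediate (not isolated)
7 | ethyl (4R,5R)-5-hydroxy-2,6,6-trimethyl-4-(triethylsilyloxy)cyclohex-1-ene-1-carboxylate | CCOC(=O)C1=C(C)C[C@@H](O[Si](CC)(CC)CC)[C@H](O)C1(C)C | intermediate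
8 | [(4R,5R)-5-hydroxy-2,6,6-trimethyl-4-(triethylsilyloxy)cyclohex-1-en-1-yl]methanol | OCC1=C(C)C[C@@H](O[Si](CC)(CC)CC)[C@H](O)C1(C)C | intermediate
9 | (4R,5R)-5-hydroxy-2,6,6-trimethyl-4-(triethylsilyloxy)cyclohex-1-ene-1-carbaldehyde | O=CC1=C(C)C[C@@H](O[Si](CC)(CC)CC)[C@H](O)C1(C)C | intermediate
10 | diethyl (2-oxopropyl)phosphonate | CCOP(=O)(CC(C)=O)OCC | starting material
11 | (3E)-4-[(4R,5R)-5-hydroxy-2,6,6-trimethyl-4-(triethylsilyloxy)cyclohex-1-en-1-yl]but-3-en-2-one | CC(=O)/C=C/C1=C(C)C[C@@H](O[Si](CC)(CC)CC)[C@H](O)C1(C)C | intermediate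
12 | vinylmagnesium bromide | C=C[Mg]Br | starting material
13 | (1E)-1-[(4R,5R)-5-hydroxy-2,6,6-trimethyl-4-(triethylsilyloxy)cyclohex-1-en-1-yl]-3-methylpenta-1,4-dien-3-ol (both epimers at C3 of the chain) | C=CC(C)(O)/C=C/C1=C(C)C[C@@H](O[Si](CC)(CC)CC)[C@H](O)C1(C)C | intermediate
14 | triphenylphosphine hydrobromide | [Br-].[PH+](c1ccccc1)(c1ccccc1)c1ccccc1 | starting material
15 | [(2E,4E)-5-[(4R,5R)-4,5-dihydroxy-2,6,6-trimethylcyclohex-1-en-1-yl]-3-methylpenta-2,4-dien-1-yl]triphenylphosphonium bromide | [Br-].CC1=C(/C=C/C(C)=C/C[P+](c2ccccc2)(c2ccccc2)c2ccccc2)C(C)(C)[C@@H](O)[C@H](O)C1 | intermediate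
16 | (2E,4E,6E)-2,7-dimethylocta-2,4,6-trienedial | O=C/C(C)=C/C=C/C=C(C)/C=O | starting material
17 | (2E,4E,6E,8E,10E,12E)-13-[(4R,5R)-4,5-dihydroxy-2,6,6-trimethylcyclohex-1-en-1-yl]-2,7,11-trimethyltrideca-2,4,6,8,10,12-hexaenal | CC1=C(/C=C/C(C)=C/C=C/C(C)=C/C=C/C=C(C)/C=O)C(C)(C)[C@@H](O)[C@H](O)C1 | intermediate
18 | sodium (2R,3R)-2-hydroxy-12'-oxo-12'-apo-β-caroten-3-yl sulfate | [Na+].CC1=C(/C=C/C(C)=C/C=C/C(C)=C/C=C/C=C(C)/C=O)C(C)(C)[C@@H](O)[C@H](OS(=O)(=O)[O-])C1 | intermediate
19 | sodium (2R,3R,2'R,3'R)-2,2',3'-trihydroxy-β,β-caroten-3-yl sulfate | [Na+].CC1=C(/C=C/C(C)=C/C=C/C(C)=C/C=C/C=C(C)/C=C/C=C(C)/C=C/C2=C(C)C[C@@H](OS(=O)(=O)[O-])[C@H](O)C2(C)C)C(C)(C)[C@@H](O)[C@H](O)C1 | intermediate (not isolated)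
20 | (2R,3R,2'R,3'R)-2,2',3'-trihydroxy-β,β-caroten-3-yl hydrogen sulfate | CC1=C(/C=C/C(C)=C/C=C/C(C)=C/C=C/C=C(C)/C=C/C=C(C)/C=C/C2=C(C)C[C@@H](OS(=O)(=O)O)[C@H](O)C2(C)C)C(C)(C)[C@@H](O)[C@H](O)C1 | target

Total step count: 11
Longest linear sequence: 11 steps (1 → 20; salt 15 enters the line a second time in step 11)

Steps most likely to fail

1. Step 2. The cycloaddition may be too slow, because the Z-methyl group of the diene hinders the s-cis conformer and the β-methyl group deactivates the ynoate; at the temperature then needed, 1,5-hydrogen shift in the diene and loss of the silyl group could compete. Fallback: setting out from diene 3, the allenic ester ethyl buta-2,3-dienoate (C=C=CC(=O)OCC), a markedly better dienophile, would be used in toluene at 80–100 °C. Cycloaddition across its activated 2,3-double bond with the same orientation should give racemic ethyl 2,2-dimethyl-6-methylidene-4-(triethylsilyloxy)cyclohex-3-ene-1-carboxylate F1. DBU in toluene should then move the exocyclic double bond into conjugation with the ester, which comes back to the route at compound 5.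

2. Step 3. The bulky borane may add slowly at C2 next to the quaternary carbon, or discriminate poorly between the two faces of the enol ether, so that the enantiomeric purity is too low. Fallback: setting out from 5, hydroboration with BH3·SMe2 (THF, 0 °C) and the same oxidative work-up should give the racemic trans ethyl 5-hydroxy-2,6,6-trimethyl-4-(triethylsilyloxy)cyclohex-1-ene-1-carboxylate F2. PPTS in EtOH would remove the silyl group to give the racemic trans ethyl 4,5-dihydroxy-2,6,6-trimethylcyclohex-1-ene-1-carboxylate F3. Burkholderia cepacia lipase with vinyl acetate in MTBE should acetylate the unhindered hydroxyl of the (4R,5R) enantiomer only, following the usual enantiopreference of lipases for secondary alcohols, to give ethyl (4R,5R)-4-acetoxy-5-hydroxy-2,6,6-trimethylcyclohex-1-ene-1-carboxylate F4, separable from the untouched (4S,5S)-diol. K2CO3 in EtOH would give ethyl (4R,5R)-4,5-dihydroxy-2,6,6-trimethylcyclohex-1-ene-1-carboxylate F5, and Et3SiCl/imidazole (DMF, 0 °C) should silylate the less hindered 4-hydroxyl, which comes back to the route at compound 7.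

3. Step 10. Sulfation may not stop at the C3 hydroxyl: over-sulfation to the bis-sulfate or partial reaction at the hindered C2 hydroxyl would give mixtures that are hard to separate. Fallback: setting out from 17, Bu2SnO in refluxing MeOH would give the 2,3-O-dibutylstannylene acetal of 17 F6, in which the less hindered oxygen on C3 is the activated one. SO3·NMe3 in dioxane/DMF at rt followed by aqueous NaHCO3 should then deliver the 3-monosulfate, which comes back to the route at compound 18.

Further compounds
F1 | step 2 | ethyl 2,2-dimethyl-6-methylidene-4-(triethylsilyloxy)cyclohex-3-ene-1-carboxylate (racemic) | CCOC(=O)C1C(=C)CC(O[Si](CC)(CC)CC)=CC1(C)C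
F2 | step 3 | racemic trans ethyl 5-hydroxy-2,6,6-trimethyl-4-(triethylsilyloxy)cyclohex-1-ene-1-carboxylate | CCOC(=O)C1=C(C)C[C@@H](O[Si](CC)(CC)CC)[C@H](O)C1(C)C.CCOC(=O)C1=C(C)C[C@H](O[Si](CC)(CC)CC)[C@@H](O)C1(C)C
F3 | step 3 | racemic trans ethyl 4,5-dihydroxy-2,6,6-trimethylcyclohex-1-ene-1-carboxylate | CCOC(=O)C1=C(C)C[C@@H](O)[C@H](O)C1(C)C.CCOC(=O)C1=C(C)C[C@H](O)[C@@H](O)C1(C)C
F4 | step 3 | ethyl (4R,5R)-4-acetoxy-5-hydroxy-2,6,6-trimethylcyclohex-1-ene-1-carboxylate | CCOC(=O)C1=C(C)C[C@@H](OC(C)=O)[C@H](O)C1(C)C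
F5 | step 3 | ethyl (4R,5R)-4,5-dihydroxy-2,6,6-trimethylcyclohex-1-ene-1-carboxylate | CCOC(=O)C1=C(C)C[C@@H](O)[C@H](O)C1(C)C
F6 | step 10 | 2,3-O-dibutylstannylene acetal of 17 | CCCC[Sn]1(CCCC)O[C@@H]2CC(C)=C(/C=C/C(C)=C/C=C/C(C)=C/C=C/C=C(C)/C=O)C(C)(C)[C@H]2O1
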